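**Retrosynthetic overview**
- The strategy rests on the C3a(OH)–C4H2–C5(O) segment of the seven-membered ring, next to C6=C7. C3a–OH with C4H2 is read as an opened spiro-oxirane on the cyclopentane. C5 is read as the α-carbon of a (Z)-allyl phenyl sulfone, which is a masked ketone.
- Endgame: the veratrate comes from the trans-3a,5-diol. The diol comes from reduction of the C5 enone directed by the C3a hydroxyl, and the enone from oxidative desulfonylation of the 5-sulfonyl hydroazulenol.
- Key disconnection C4–C5: the lithiated sulfone opens the oxirane CH2 and closes the cycloheptene. This is the second ring, built on the finished cyclopentane.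
- The oxirane comes from the C3a ketone and a sulfur ylide, with carbon entering anti to isopropyl. The (Z)-chain comes from Still–Gennari olefination, reduction, bromination and sulfinate displacement.
- The cyclopentane (first ring) comes from (S)-limonene by ozonolysis and aldol ring contraction, and C8a from a Johnson–Claisen shift anti to isopropyl. Stereocontrol is relayed C3 → C8a → C3a → C5.

Key step: step 13

Remark: azulene numbering of the target is used for all intermediates. The two 5-sulfonyl hydroazulenes are drawn as the 5R epimer, although C5 is not controlled there and is erased later.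

**Step 1**
Reactants: 1 (S)-(−)-limonene
Product: 2 (S)-p-menth-1-ene [(4S)-1-methyl-4-(propan-2-yl)cyclohex-1-ene]
Conditions: H2 (1 atm), RhCl(PPh3)3 (cat.), toluene–EtOH, rt
Reagents that add atoms: none
Why: Chemoselective homogeneous hydrogenation, in which RhCl(PPh3)3 saturates the unhindered 1,1-disubstituted isopropenyl alkene much faster than the trisubstituted ring alkene and leaves the stereocentre (future C3) untouched.

**Step 2**
Reactants: 2 (S)-p-menth-1-ene
Product: 3 (S)-6-oxo-3-(propan-2-yl)heptanal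
Conditions: O3, CH2Cl2, −78 °C; Me2S, −78 °C → rt
Reagents that add atoms: ozone, [O-][O+]=O
Why: Ozonolysis with reductive work-up cleaves the only alkene to the 1,6-keto aldehyde, and the stereocentre is β to the aldehyde and so cannot enolise.

**Step 3**
Reactants: 3 (S)-6-oxo-3-(propan-2-yl)heptanal
Product: 4 (R)-2-methyl-5-(propan-2-yl)cyclopent-1-ene-1-carbaldehyde
Conditions: piperidine (cat.), AcOH (cat.), toluene, reflux, Dean–Stark
Reagents that add atoms: none
Why: Amine-catalysed intramolecular aldol condensation, in which the piperidine enamine of the aldehyde (future C3a) adds to the methyl ketone (future C8a) in a 5-exo-trig closure and loss of water gives the tetrasubstituted enal, forming the cyclopentane ring with C4, the C8a methyl and the C3 isopropyl group in place.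

**Step 4**
Reactants: 4 (R)-2-methyl-5-(propan-2-yl)cyclopent-1-ene-1-carbaldehyde
Product: 5 [(R)-2-methyl-5-(propan-2-yl)cyclopent-1-en-1-yl]methanol
Conditions: i-Bu2AlH, CH2Cl2, −78 °C; aq. potassium sodium tartrate
Reagents that add atoms: none
Why: 1,2-Reduction of the enal at low temperature gives the primary allylic alcohol without touching the tetrasubstituted alkene.

**Step 5**
Reactants: 5 [(R)-2-methyl-5-(propan-2-yl)cyclopent-1-en-1-yl]methanol; 6 triethyl orthoacetate
Product: 8 ethyl 2-[(1R,3R)-1-methyl-2-methylidene-3-(propan-2-yl)cyclopentyl]acetate, via mixed ketene acetal 7 (not isolated)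
Conditions: MeC(OEt)3 (excess), EtCO2H (cat.), 140–160 °C, EtOH distilled off
Reagents that add atoms: triethyl orthoacetate, CC(OCC)(OCC)OCC
Why: Johnson orthoester Claisen rearrangement, in which acetal exchange and loss of ethanol give 7 and its suprafacial [3,3]-shift runs on the ring face anti to the adjacent C3 isopropyl group, so the new C8a–C8 bond is trans to isopropyl (C8a R) and the alkene moves to the exocyclic C3a=C4 position.

**Step 6**
Reactants: 8 ethyl 2-[(1R,3R)-1-methyl-2-methylidene-3-(propan-2-yl)cyclopentyl]acetate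
Product: 9 ethyl 2-[(1R,3R)-1-methyl-2-oxo-3-(propan-2-yl)cyclopentyl]acetate
Conditions: O3, CH2Cl2, −78 °C; Me2S, −78 °C → rt
Reagents that add atoms: ozone, [O-][O+]=O
Why: Ozonolysis of the only alkene with neutral reductive work-up gives the C3a ketone without epimerising C3, now α to the carbonyl; direct peracid epoxidation of 8 is avoided because it would deliver oxygen to the open face anti to isopropyl and give the wrong C3a configuration.

**Step 7**
Reactants: 9 ethyl 2-[(1R,3R)-1-methyl-2-oxo-3-(propan-2-yl)cyclopentyl]acetate; 10 trimethylsulfonium iodide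
Product: 11 ethyl 2-[(3S,4R,7R)-4-methyl-7-(propan-2-yl)-1-oxaspiro[2.4]heptan-4-yl]acetate
Conditions: Me3SI (1.3 equiv), NaH, DMSO–THF, 0 °C; then 9, 0 °C → rt
Reagents that add atoms: trimethylsulfonium iodide, C[S+](C)C.[I-]
Why: Corey–Chaykovsky epoxidation, in which the unstabilised ylide adds irreversibly to the carbonyl face anti to the C3 isopropyl group (past the pseudo-axial C3–H instead of the pseudo-axial C8a methyl) and 3-exo-tet closure of the betaine leaves C4 anti and oxygen syn to isopropyl (C3a S), as is known for 2,2,5-trisubstituted cyclopentanones; the neopentyl-type ester reacts more slowly than the ketone.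

**Step 8**
Reactants: 11 ethyl 2-[(3S,4R,7R)-4-methyl-7-(propan-2-yl)-1-oxaspiro[2.4]heptan-4-yl]acetate
Product: 12 2-[(3S,4R,7R)-4-methyl-7-(propan-2-yl)-1-oxaspiro[2.4]heptan-4-yl]acetaldehyde
Conditions: i-Bu2AlH (1.1 equiv), toluene, −78 °C; MeOH, then aq. potassium sodium tartrate
Reagents that add atoms: none
Why: Partial ester reduction, in which the aluminium hemiacetal is stable at −78 °C and collapses to the aldehyde only on work-up, and the oxirane is not opened at this temperature.

**Step 9**
Reactants: 12 2-[(3S,4R,7R)-4-methyl-7-(propan-2-yl)-1-oxaspiro[2.4]heptan-4-yl]acetaldehyde; 13 ethyl 2-[bis(2,2,2-trifluoroethoxy)phosphoryl]propanoate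
Product: 14 ethyl (Z)-2-methyl-4-[(3S,4R,7R)-4-methyl-7-(propan-2-yl)-1-oxaspiro[2.4]heptan-4-yl]but-2-enoate
Conditions: 13, KN(SiMe3)2, 18-crown-6, THF, −78 °C; then 12; aq. NH4Cl
Reagents that add atoms: ethyl 2-[bis(2,2,2-trifluoroethoxy)phosphoryl]propanoate, CCOC(=O)C(C)P(=O)(OCC(F)(F)F)OCC(F)(F)F
Why: Still–Gennari variant of the Horner–Wadsworth–Emmons olefination, in which fast irreversible elimination from the kinetic adduct of the electron-poor phosphonate gives the (Z)-trisubstituted enoate and places C5 cis to C8, as the later ring closure requires.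

**Step 10**
Reactants: 14 ethyl (Z)-2-methyl-4-[(3S,4R,7R)-4-methyl-7-(propan-2-yl)-1-oxaspiro[2.4]heptan-4-yl]but-2-enoate
Product: 15 (Z)-2-methyl-4-[(3S,4R,7R)-4-methyl-7-(propan-2-yl)-1-oxaspiro[2.4]heptan-4-yl]but-2-en-1-ol
Conditions: i-Bu2AlH (2.2 equiv), CH2Cl2, −78 °C; aq. potassium sodium tartrate
Reagents that add atoms: none
Why: 1,2-Reduction of the enoate to the allylic alcohol keeps the alkene geometry and is much faster than oxirane opening at −78 °C.

**Step 11**
Reactants: 15 (Z)-2-methyl-4-[(3S,4R,7R)-4-methyl-7-(propan-2-yl)-1-oxaspiro[2.4]heptan-4-yl]but-2-en-1-ol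
Product: 16 (3S,4R,7R)-4-[(Z)-4-bromo-3-methylbut-2-en-1-yl]-4-methyl-7-(propan-2-yl)-1-oxaspiro[2.4]heptane
Conditions: CBr4, PPh3, 2,6-lutidine (buffer), CH2Cl2, −20 → 0 °C
Reagents that add atoms: carbon tetrabromide, BrC(Br)(Br)Br
Why: Appel reaction, in which bromide displaces the alkoxyphosphonium group by SN2 under buffered near-neutral conditions, so no allyl cation forms and both the (Z)-alkene and the oxirane survive.

**Step 12**
Reactants: 16 (3S,4R,7R)-4-[(Z)-4-bromo-3-methylbut-2-en-1-yl]-4-methyl-7-(propan-2-yl)-1-oxaspiro[2.4]heptane; 17 sodium benzenesulfinate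
Product: 18 (3S,4R,7R)-4-methyl-4-[(Z)-3-methyl-4-(phenylsulfonyl)but-2-en-1-yl]-7-(propan-2-yl)-1-oxaspiro[2.4]heptane
Conditions: PhSO2Na, DMF, 0 °C → rt
Reagents that add atoms: sodium benzenesulfinate, [Na+].[O-]S(=O)c1ccccc1
Why: SN2 S-alkylation of the ambident sulfinate at the primary allylic bromide gives the sulfone with the geometry retained, as in the nerol and geraniol series, and sulfinate is too weak a nucleophile to open the oxirane.

**Step 13**
Reactants: 18 (3S,4R,7R)-4-methyl-4-[(Z)-3-methyl-4-(phenylsulfonyl)but-2-en-1-yl]-7-(propan-2-yl)-1-oxaspiro[2.4]heptane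
Product: 20 (3R,3aS,5R,8aR)-6,8a-dimethyl-5-(phenylsulfonyl)-3-(propan-2-yl)-1,2,3,3a,4,5,8,8a-octahydroazulen-3a-ol, via lithiated allyl sulfone 19 (not isolated)
Conditions: n-BuLi (1.05 equiv), THF–DMPU (5:1), 0.01 M, −78 °C → rt; aq. NH4Cl
Reagents that add atoms: none
Why: n-BuLi removes a C5 proton (allylic and α to sulfonyl) to give 19, whose α-carbon attacks the oxirane methylene C4 from the rear of the C4–O bond in an SN2 opening that forms C4–C5 and frees the C3a alkoxide; the closest known reaction type is the ring-forming alkylation of α-sulfonyl carbanions by tethered epoxides. The cycloheptene closes in a 7-endo-tet mode with respect to the oxirane (both oxirane carbons end up in the new ring), which is geometrically accessible because the C8a side chain and C4 lie on the same cyclopentane face, anti to isopropyl, so C5 can reach the backside of C4–O at a C5···C4–C3a angle near 120°. On the electrophile, selectivity comes from substitution, since the competing 6-exo attack would have to hit C3a, a fully substituted carbon flanked by quaternary C8a and branched C3. On the nucleophile, the usual α-preference of lithiated allyl sulfones is reinforced because γ-attack through C7 would need a five-membered transition state that cannot align with the C4–O bond. The (Z)-geometry needed for a cis-cycloheptene is kept because the charge stays largely on C5 and C6=C7 does not rotate at low temperature, and high dilution suppresses intermolecular opening. C3a keeps the configuration set in step 7 because its C–O bond is not broken, while the only new centre, C5, is uncontrolled (it can equilibrate through the carbanion) and is erased in step 15.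

**Step 14**
Reactants: 20 (3R,3aS,5R,8aR)-6,8a-dimethyl-5-(phenylsulfonyl)-3-(propan-2-yl)-1,2,3,3a,4,5,8,8a-octahydroazulen-3a-ol
Product: 21 trimethylsilyl ether of 20 at C3a–O
Conditions: TMSOTf, 2,6-lutidine, CH2Cl2, 0 °C
Reagents that add atoms: trimethylsilyl trifluoromethanesulfonate, C[Si](C)(C)OS(=O)(=O)C(F)(F)F
Why: Silylation of the hindered tertiary alcohol with the strong silyl triflate/lutidine pair; the mask is needed because a free C3a alkoxide next to the C5 ketone formed in step 15 would be an aldolate prone to retro-aldol ring opening.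

**Step 15**
Reactants: 21 trimethylsilyl ether of 20
Product: 23 (3R,3aS,8aR)-6,8a-dimethyl-3-(propan-2-yl)-3a-(trimethylsilyloxy)-2,3,3a,4,8,8a-hexahydroazulen-5(1H)-one, via lithiated sulfone 22 (not isolated)
Conditions: n-BuLi, THF, −78 °C; MoO5·py·HMPA, −78 → −20 °C; aq. Na2SO3, aq. NH4Cl
Reagents that add atoms: oxodiperoxomolybdenum–pyridine–HMPA complex, O=[Mo]12(OO1)OO2.c1ccncc1.CN(C)P(=O)(N(C)C)N(C)C
Why: Oxidative desulfonylation, in which carbanion 22 takes electrophilic oxygen from the peroxo complex at C5 and the resulting α-oxido sulfone expels benzenesulfinate to give the conjugated enone, erasing the C5 centre.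

**Step 16**
Reactants: 23 (3R,3aS,8aR)-6,8a-dimethyl-3-(propan-2-yl)-3a-(trimethylsilyloxy)-2,3,3a,4,8,8a-hexahydroazulen-5(1H)-one
Product: 24 (3R,3aS,8aR)-3a-hydroxy-6,8a-dimethyl-3-(propan-2-yl)-2,3,3a,4,8,8a-hexahydroazulen-5(1H)-one
Conditions: HF·pyridine, pyridine–THF, 0 °C
Reagents that add atoms: none
Why: Fluoride-driven Si–O cleavage in a buffered medium frees the tertiary alcohol without base (retro-aldol) or strong acid (dehydration).

**Step 17**
Reactants: 24 (3R,3aS,8aR)-3a-hydroxy-6,8a-dimethyl-3-(propan-2-yl)-2,3,3a,4,8,8a-hexahydroazulen-5(1H)-one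
Product: 25 (3R,3aS,5R,8aR)-6,8a-dimethyl-3-(propan-2-yl)-1,2,3,3a,4,5,8,8a-octahydroazulene-3a,5-diol
Conditions: Me4NBH(OAc)3, MeCN–AcOH (1:1), −30 → 0 °C
Reagents that add atoms: none
Why: Evans–Saksena hydroxyl-directed reduction, in which exchange of an acetate on boron for the C3a hydroxyl ties the hydride to the face carrying that oxygen, so intramolecular 1,2-delivery to C5 places the new hydroxyl trans to C3a–OH (C5 R); the free reagent is too weak to reduce the enone intermolecularly or in the 1,4 sense.

**Step 18**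
Reactants: 25 (3R,3aS,5R,8aR)-6,8a-dimethyl-3-(propan-2-yl)-1,2,3,3a,4,5,8,8a-octahydroazulene-3a,5-diol; 26 3,4-dimethoxybenzoyl chloride
Product: 27 (3R,3aS,5R,8aR)-3a-hydroxy-6,8a-dimethyl-3-(propan-2-yl)-1,2,3,3a,4,5,8,8a-octahydroazulen-5-yl 3,4-dimethoxybenzoate (target)
Conditions: 26, Et3N, DMAP (cat.), CH2Cl2, 0 °C → rt
Reagents that add atoms: 3,4-dimethoxybenzoyl chloride, COc1ccc(C(=O)Cl)cc1OC
Why: DMAP-catalysed acylation reacts only at the secondary allylic C5 hydroxyl, since the tertiary C3a hydroxyl, flanked by quaternary C8a and the cis isopropyl group, is inert.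

**Compound list**
1 | (S)-(−)-limonene | CC1=CC[C@@H](C(C)=C)CC1 | starting material
2 | (S)-p-menth-1-ene | CC1=CC[C@@H](C(C)C)CC1 | intermediate
3 | (S)-6-oxo-3-(propan-2-yl)heptanal | O=CC[C@@H](C(C)C)CCC(C)=O | intermediate
4 | (R)-2-methyl-5-(propan-2-yl)cyclopent-1-ene-1-carbaldehyde | O=CC1=C(C)CC[C@@H]1C(C)C | intermediate
5 | [(R)-2-methyl-5-(propan-2-yl)cyclopent-1-en-1-yl]methanol | OCC1=C(C)CC[C@@H]1C(C)C | intermediate
6 | triethyl orthoacetate | CC(OCC)(OCC)OCC | starting material
7 | mixed ketene acetal of 5 (1-ethoxyvinyl ether, not isolated) | C=C(OCC)OCC1=C(C)CC[C@@H]1C(C)C | intermediate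
8 | ethyl 2-[(1R,3R)-1-methyl-2-methylidene-3-(propan-2-yl)cyclopentyl]acetate | C=C1[C@@H](C(C)C)CC[C@]1(C)CC(=O)OCC | intermediate
9 | ethyl 2-[(1R,3R)-1-methyl-2-oxo-3-(propan-2-yl)cyclopentyl]acetate | O=C1[C@@H](C(C)C)CC[C@]1(C)CC(=O)OCC | intermediate
10 | trimethylsulfonium iodide | C[S+](C)C.[I-] | starting material
11 | ethyl 2-[(3S,4R,7R)-4-methyl-7-(propan-2-yl)-1-oxaspiro[2.4]heptan-4-yl]acetate | C1O[C@]12[C@@H](C(C)C)CC[C@]2(C)CC(=O)OCC | intermediate
12 | 2-[(3S,4R,7R)-4-methyl-7-(propan-2-yl)-1-oxaspiro[2.4]heptan-4-yl]acetaldehyde | C1O[C@]12[C@@H](C(C)C)CC[C@]2(C)CC=O | intermediate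
13 | ethyl 2-[bis(2,2,2-trifluoroethoxy)phosphoryl]propanoate | CCOC(=O)C(C)P(=O)(OCC(F)(F)F)OCC(F)(F)F | starting material
14 | ethyl (Z)-2-methyl-4-[(3S,4R,7R)-4-methyl-7-(propan-2-yl)-1-oxaspiro[2.4]heptan-4-yl]but-2-enoate | C1O[C@]12[C@@H](C(C)C)CC[C@]2(C)C/C=C(/C)C(=O)OCC | intermediate
15 | (Z)-2-methyl-4-[(3S,4R,7R)-4-methyl-7-(propan-2-yl)-1-oxaspiro[2.4]heptan-4-yl]but-2-en-1-ol | C1O[C@]12[C@@H](C(C)C)CC[C@]2(C)C/C=C(/C)CO | intermediate
16 | (3S,4R,7R)-4-[(Z)-4-bromo-3-methylbut-2-en-1-yl]-4-methyl-7-(propan-2-yl)-1-oxaspiro[2.4]heptane | C1O[C@]12[C@@H](C(C)C)CC[C@]2(C)C/C=C(/C)CBr | intermediate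
17 | sodium benzenesulfinate | [Na+].[O-]S(=O)c1ccccc1 | starting material
18 | (3S,4R,7R)-4-methyl-4-[(Z)-3-methyl-4-(phenylsulfonyl)but-2-en-1-yl]-7-(propan-2-yl)-1-oxaspiro[2.4]heptane (key precursor) | C1O[C@]12[C@@H](C(C)C)CC[C@]2(C)C/C=C(/C)CS(=O)(=O)c3ccccc3 | intermediate
19 | α-lithiated allyl sulfone from 18 (not isolated) | C1O[C@]12[C@@H](C(C)C)CC[C@]2(C)C/C=C(/C)C([Li])S(=O)(=O)c3ccccc3 | intermediate
20 | (3R,3aS,5R,8aR)-6,8a-dimethyl-5-(phenylsulfonyl)-3-(propan-2-yl)-1,2,3,3a,4,5,8,8a-octahydroazulen-3a-ol (key product, C5 drawn as one epimer) | O=S(=O)(c1ccccc1)[C@@H]2C[C@]3(O)[C@@H](C(C)C)CC[C@]3(C)CC=C2C | intermediate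
21 | C3a-O-trimethylsilyl ether of 20 | O=S(=O)(c1ccccc1)[C@@H]2C[C@]3(O[Si](C)(C)C)[C@@H](C(C)C)CC[C@]3(C)CC=C2C | intermediate
22 | C5-lithiated sulfone from 21 (not isolated) | [Li]C2(S(=O)(=O)c1ccccc1)C[C@]3(O[Si](C)(C)C)[C@@H](C(C)C)CC[C@]3(C)CC=C2C | intermediate
23 | (3R,3aS,8aR)-6,8a-dimethyl-3-(propan-2-yl)-3a-(trimethylsilyloxy)-2,3,3a,4,8,8a-hexahydroazulen-5(1H)-one | O=C2C[C@]3(O[Si](C)(C)C)[C@@H](C(C)C)CC[C@]3(C)CC=C2C | intermediate
24 | (3R,3aS,8aR)-3a-hydroxy-6,8a-dimethyl-3-(propan-2-yl)-2,3,3a,4,8,8a-hexahydroazulen-5(1H)-one | O=C2C[C@]3(O)[C@@H](C(C)C)CC[C@]3(C)CC=C2C | intermediate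
25 | (3R,3aS,5R,8aR)-6,8a-dimethyl-3-(propan-2-yl)-1,2,3,3a,4,5,8,8a-octahydroazulene-3a,5-diol | O[C@@H]2C[C@]3(O)[C@@H](C(C)C)CC[C@]3(C)CC=C2C | intermediate
26 | 3,4-dimethoxybenzoyl chloride | COc1ccc(C(=O)Cl)cc1OC | starting material
27 | (3R,3aS,5R,8aR)-3a-hydroxy-6,8a-dimethyl-3-(propan-2-yl)-1,2,3,3a,4,5,8,8a-octahydroazulen-5-yl 3,4-dimethoxybenzoate | COc1ccc(C(=O)O[C@@H]2C[C@]3(O)[C@@H](C(C)C)CC[C@]3(C)CC=C2C)cc1OC | target

**Total step count:** 18. **Longest linear sequence:** 18 steps, from 1 to 27.

**Steps most likely to fail**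

1. **Step 13.** The seven-membered closure at a neopentyl-type oxirane carbon may be slow. Intermolecular opening, loss of the (Z)-geometry of the allyl anion on warming, or reaction through the γ-carbon could then compete.
   Fallback: separate the bond formation from the ring closure.
   - Starting from 12, Wittig methylenation (MePPh3Br, KN(SiMe3)2, THF) should give the allyl spiro-epoxide F1.
   - Methallyl phenyl sulfone F2, made from methallyl chloride and 17 in DMF, is lithiated (n-BuLi, THF–DMPU) and opens F1 intermolecularly at C4 to give the hydroxy sulfone diene F3.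
   - Ring-closing metathesis with the second-generation Grubbs catalyst in refluxing toluene then forms C6=C7, which can only be cis in a seven-membered ring. This returns to the route at 20.

2. **Step 15.** Oxygen transfer may be incomplete or may occur at the γ-carbon C7. Unreacted carbanion may also add to the enone as it forms.
   Fallback: replace oxygen transfer by sulfur transfer and hydrolysis.
   - Starting from 21, lithiation and quenching with MeSSMe should give the 5-methylsulfanyl-5-phenylsulfonyl compound F4, which already has the oxidation level of a ketone.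
   - In aqueous acidic methanol, sulfur-assisted loss of sulfinate and hydrolysis of the thionium ion unmask the C5 carbonyl and also remove the silyl group. This returns to the route at 24.

3. **Step 7.** The basic ylide may enolise the hindered ketone and epimerise C3. It may also attack the ester, or facial selectivity may erode.
   Fallback: build the oxirane stepwise.
   - Starting from 9, PhSCH2Li (thioanisole, n-BuLi, DABCO, THF) is added at −78 °C, where enolisation and ester attack are slow. Addition from the same face anti to isopropyl should give the β-hydroxy sulfide F5.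
   - S-methylation with Me3OBF4 in CH2Cl2 gives the sulfonium salt F6.
   - NaH in THF closes the oxirane by internal displacement. This returns to the route at 11.

**Further compounds**
F1 | step 13 | (3S,4R,7R)-4-methyl-7-(propan-2-yl)-4-(prop-2-en-1-yl)-1-oxaspiro[2.4]heptane | C1O[C@]12[C@@H](C(C)C)CC[C@]2(C)CC=C
F2 | step 13 | methallyl phenyl sulfone | C=C(C)CS(=O)(=O)c1ccccc1
F3 | step 13 | (1S,2R,5R)-2-methyl-1-[3-methyl-2-(phenylsulfonyl)but-3-en-1-yl]-5-(propan-2-yl)-2-(prop-2-en-1-yl)cyclopentan-1-ol (sulfonyl carbon as epimer mixture) | C=C(C)C(S(=O)(=O)c1ccccc1)C[C@]2(O)[C@@H](C(C)C)CC[C@]2(C)CC=C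
F4 | step 15 | (3R,3aS,8aR)-6,8a-dimethyl-5-(methylsulfanyl)-5-(phenylsulfonyl)-3-(propan-2-yl)-3a-(trimethylsilyloxy)-1,2,3,3a,4,5,8,8a-octahydroazulene | CSC2(S(=O)(=O)c1ccccc1)C[C@]3(O[Si](C)(C)C)[C@@H](C(C)C)CC[C@]3(C)CC=C2C
F5 | step 7 | ethyl 2-[(1R,2S,3R)-2-hydroxy-1-methyl-2-[(phenylsulfanyl)methyl]-3-(propan-2-yl)cyclopentyl]acetate | c1ccccc1SC[C@]2(O)[C@@H](C(C)C)CC[C@]2(C)CC(=O)OCC
F6 | step 7 | S-methyl sulfonium tetrafluoroborate of F5 | C[S+](c1ccccc1)C[C@]2(O)[C@@H](C(C)C)CC[C@]2(C)CC(=O)OCC.F[B-](F)(F)F
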